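The ratio of J to Q in the elm flask was 1.50, the same as in the alder run, and Z was the same 0.00750 M. So I treated elm as alder diluted 2.50-fold and asked how much slower its clock ran.

| setting | alder | birch | oak | cedar | elm |
|---|---|---|---|---|---|
| Q | 0.150 M | 0.300 M | 0.150 M | 0.150 M | 0.0600 M |
| J | 0.225 M | 0.225 M | 0.110 M | 0.225 M | 0.0900 M |
| Z | 0.00750 M | 0.00750 M | 0.00750 M | 0.00750 M | 0.00750 M |
| X |  |  |  | 0.0450 M |  |
| time |  |  |  |  | 87 min |

| alder run: time / min | alder run: [X] / M | birch run: time / min | birch run: [X] / M | oak run: time / min | oak run: [X] / M | cedar run: time / min | cedar run: [X] / M |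
|---|---|---|---|---|---|---|---|
| 3.1 | 0.0103 | 3.1 | 0.0172 | 3.1 | 0.0066 | 3.1 | 0.0547 |
| 9.5 | 0.0291 | 9.5 | 0.0450 | 9.5 | 0.0195 | 9.5 | 0.0697 |
| 18 | 0.0474 | 18 | 0.0750 | 18 | 0.0330 | 18 | 0.0886 |
| 29 | 0.0667 | 29 | 0.1030 | 29 | 0.0436 | 29 | 0.1057 |
| 41 | 0.0807 | 41 | 0.1243 | 41 | 0.0542 | 41 | 0.1170 |
| 55 | 0.0891 | 55 | 0.1430 | 55 | 0.0648 | 55 | 0.1247 |
| 70 | 0.0963 | 70 | 0.1536 | 70 | 0.0703 | 70 | 0.1277 |
| 87 | 0.1009 | 87 | 0.1621 | 87 | 0.0764 | 87 | 0.1297 |

(standard deviation of a reading: 0.001 M)

* reaction order in [Q] at the outset, round the charge of the alder run, defined at two percent of the Q turned into X (one fixed amount of X, the same in the runs compared)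
* reaction order in [J] at the outset, round the charge of the alder run, defined at two percent of the Q turned into X
* X in the elm run at 87 min, as a share of the Q charged

- Overall: Q + J -> X, with Z as catalyst.
- Constant volume, constant temperature.
- Bound and free are read together.
- An order is taken over about fifteen percent of the charge, up and down.

If the rate at fixed Z is a power of the concentrations, a diluted copy reaches any share of its Q later by a power of the dilution, and that power is the total order less one. Birch and oak were nearly such a pair, with J to Q of 0.750 and 0.733, Q a factor 2.00 apart, and the same Z. Birch read a quarter of its Q at 18.0 min. Oak rose 9.64 × 10⁻⁴ M min⁻¹ between its readings at 18 min and 29 min, and by interpolation reached the same share at 22.7 min. The logarithm of that time ratio over the logarithm of the dilution gave 0.333, my dilution exponent, the power of the dilution by which the time to a fixed share of Q grows at fixed Z and fixed J to Q.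

On that exponent I took elm at 87 min to stand for alder at 64.1 min, which lies between the alder readings at 55 min and 70 min, where alder rose 4.80 × 10⁻⁴ M min⁻¹. Before taking the number, I asked what each input could do to it:

| Input | Supposed error | Shift in the elm share |
|---|---|---|
| Oak reading, through the exponent | 0.001 M, so 0.0646 in the exponent | 1.2 percentage points |
| Alder reading near the matched time | 0.001 M | 0.67 points |
| Cedar readings | any | none, as they enter no step of this reckoning |

The exponent weighed more than the alder reading. Its unpriced risk was that it was read at a lower J to Q than elm's. I committed to 62.3% of the Q charged.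

The forecast, made from the same runs, gave an order of 0.76 in Q (0.6 to 0.9), 0.52 in J (0.35 to 0.7), and 62% for elm (53% to 71%), with the words “Allowing for the stall gives about 62%”. My figure came by the diluted clock instead.

    Z + Q ⇌ ZQ, settled at all times (3.180 M⁻¹)
    ZQ + J → X + Z + L (17.64 M⁻¹ min⁻¹)
    X + J → G (0.06840 M⁻¹ min⁻¹)
    2 J ⇌ J2, settled at all times (10.20 M⁻¹)

The simulation gave 60.5% for elm, with orders 0.71 in Q and 0.62 in J. The simulated times to a quarter of the Q charged were 22.3 min in oak and 18.2 min in birch. By interpolation in the alder readings, alder reached elm's share of its Q, 0.0908 M, at 58.6 min, so the exponent between alder and elm read 0.431, larger than my 0.333. Carried back to the pair it was read from, my exponent takes oak's simulated time to 17.7 min for birch, whose simulated time is 18.2 min.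

All runs are calculated with made-up constants; noise was put on by code.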